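**Assumption (one line):** locants C1–C14 are those of the germacrane skeleton (C15 is the methyl on C4); the propenyl ether is drawn E as the iridium catalyst delivers it, its geometry being lost when C10 becomes sp2; compounds 1, 5, 9 and 10 are taken as commercial.

## The problem

The target is a germacranolide whose ten-membered carbocycle C1–C10 is bridged by an oxygen between C1 and C4, so that C1–C4 and this oxygen form a 3(2H)-furanone. The carbocycle is also trans-fused across C6–C7 to an α-methylene-γ-butyrolactone (C11–C13, ring oxygen on C6). Five stereocentres must be set. Quaternary C4 (S) is insulated from the others by the C5 methylene and needs its own source. C6 (S), C7 (R), C8 (R) and C9 (S) are contiguous: C6/C7 need external control relative to C4, C7 can then direct C8, and the ring with its C8 substituent directs C9. Direct closure of a ten-membered ring is entropically and transannularly costly. The alkenes C11=C13, C10=C14 and C1=C2, the methacrylate and the α-acyloxy allylic alcohol are Michael acceptors or base-labile and must appear late. The enabling feature is that C3 and C9 are both carbonyl-level carbons, 1,5-related through C2–C1–C10, with C1 bearing the ether oxygen of C4. This is the pattern left when a C1=C10 enol ether, tethered through the C4 oxygen, is inserted into the C2–C9 bond of a cyclooctane-1,3-dione by [2+2] photocycloaddition and retro-aldol cleavage.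

## Retrosynthesis

**40 back to 30 (functional-group adjustments).** No skeletal bond is cut. The C9 alcohol comes from enone 39, the ester from alcohol 38, C11=C13 from Mannich base 33, C10=C14 from the C10 methyl group of 33 by selenoxide elimination, and C1=C2 of furanone 32 by dehydrogenation of dione 30. This order keeps every Michael acceptor out of the synthesis until the ring exists. Dione 30 has only sp3 ring carbons beside its two ketones. The forward steps must address the ketones one at a time: kinetic C2 enolization first, after which C10–H is the most acidic site and masks C9 during lactone enolate chemistry.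

**30 back to 28 (key disconnection).** C1–C2 and C9–C10 are cut and C2–C9 is restored, giving the lactone-fused cyclooctenone enol acetate 28 with an O-propenyl group on C4. The neighbouring cuts (C2–C3 or C9–C10 macrocyclization) would close the ten-membered ring against entropy and transannular strain. Ring expansion asks only for an eight-membered ring and pays for the growth with cyclobutane strain. The oxygen bridge and the C1 configuration come with it. C1, C10 and C14 shrink to a three-carbon ether substituent. The forward reaction must add "straight" (C2 to C1, C9 to C10), and the enol oxygen must sit on C9.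

**28 back to 24 (eight-membered ring).** Isomerization (27), enol acetylation (26) and oxidation (25) lead back to a C2–C9 aldol bond, cut to bromoketone aldehyde 24. C2–C9 is the only ring bond flanked by two carbonyl-level carbons. Metathesis is excluded by the allyl ether, which would close a six-membered ring instead. Reductive aldol closure of a bromoketone onto an aldehyde with SmI2 has eight-membered precedent. The precursor is an open chain on a trans-lactone. The forward step needs dilution and a reductant that spares the α-alkoxy ketone.

**24 back to 14 (C9 and the C8 stereocentre).** C8–C9 is cut: C9 is added to acid 14 as a diazomethyl carbon (16), unmasked as hydroxymethyl ketone 18. The C8 carbinol is set by hydroxyl-directed reduction to diol 19, where Felkin–Anh control from C7 gives the required configuration. Addition of a C9 nucleophile to a C8 aldehyde would give the opposite epimer under the same model, so the ketone-reduction order is chosen. Silylation (20), bromination of the C3 methyl ketone (22) and unveiling of the aldehyde (23, 24) follow.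

**14 back to 11 and 8 (C6–C7 and the lactone).** The C6–C7 bond and the lactone C–O bond are cut by an auxiliary-controlled syn-aldol between succinate imide 11 and keto aldehyde 8, giving lactone imide 13. An uncontrolled succinate aldol would be indifferent to C4, which is 1,3-remote. The oxazolidinone fixes C6 and C7 in one step, and its carbonyl becomes C8. The fragments are a four-carbon imide and a six-carbon aldehyde.

**8 back to 1 (citramalate fragment).** C2–C3 is cut (methyllithium on lactone 6), then the allyl ether (4 plus 5), then the lactone to (S)-citramalic acid 1 via dioxolanone 2. Allylating at the lactone stage avoids β-elimination, which threatens an O-alkylated citramalate diester. Installing the methyl ketone before the aldol avoids a late organometallic addition in the presence of the lactone.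

## Roads not taken

**Alternative 1:** The cut is the C6 carbinol and lactone C–O bond. A ketoreductase (NADPH, glucose dehydrogenase recycling) would reduce the C6 ketone of the epimerizing acylsuccinate A1, and the γ-hydroxy ester would close on C12 to give trans-paraconate A2.
- Merits: one catalytic step sets C6 and C7 from dimethyl succinate without an auxiliary. For this stereodiad alone it is shorter and more atom-economical than steps 6–8 here, and this is conceded.
- Weak points: an enzyme must accept the quaternary dioxolanone side chain with anti selectivity. The new hydroxyl is γ to both C12 and the activated dioxolanone carbonyl C3, so lactonization on the wrong carbonyl competes. The tertiary oxygen stays locked, so the propenyl ether would have to be made later on a hindered alcohol beside a lactone. The C8 ester still needs homologation, and the ten-membered ring is not addressed.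
- Comparison: the chosen plan offers a predictable Zimmerman–Traxler outcome without screening, with the O-allyl group and the C3 methyl ketone already in place.

**Alternative 2:** The cut is C6–C10 of the oxygen-bridged hydroazulene A3 (from a furan [4+3] cycloaddition). The C6 alkoxide expels the C14 mesylate and Grob fragmentation gives cyclodecenone A4.
- Merits: Grob fragmentation is a more secure entry to ten-membered rings than an untested photochemical expansion, and this is conceded. C10=C14 and the oxygen bridge arrive directly.
- Weak points: C4 must be set enantioselectively in the cycloaddition instead of from the chiral pool. The fragmentation needs an anti-periplanar C6–C10/C14–O array in a rigid tricycle. The C6 ketone must then be reduced and lactonized with control. The C7 side chain and the C8 and C9 oxygens must be placed on a crowded bicycle. The enol ether at C2=C3 still has to be transposed to the C1=C2 furanone.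
- Comparison: the chosen plan settles C4 and C6–C8 by acyclic control before any medium ring exists and accepts the photochemical risk in exchange.

**Alternative 3:** The cut is C2–C3. CrCl2 with catalytic NiCl2 (divalent chromium and nickel) would convert iodoalkyne aldehyde A5 into an alkynylchromium that closes the ten-membered cycloalkynol A6. Oxidation and oxa-Michael closure would then give the furanone.
- Merits: A6 already carries the methacrylate and both methylenes, and the conditions tolerate them. The endgame is shorter than steps 21–27 and needs no late enolate chemistry. This is a real advantage.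
- Weak points: A5 must carry five stereocentres and three Michael acceptors through a long linear sequence. The closure forms a bent ten-membered cycloalkyne against entropy, at high dilution with excess chromium.
- Comparison: the chosen plan sets a strain-driven ring growth from an easier eight-membered ring against this, and sensitive alkenes are absent until the ring is built.

Key step: step 20

## Route

Step 1
Reactants: 1 (S)-citramalic acid
Product: 2 2-[(4S)-2,2,4-trimethyl-5-oxo-1,3-dioxolan-4-yl]acetic acid
Conditions: Me2C(OMe)2, cat. TsOH, rt
Reagents that add atoms: 2,2-dimethoxypropane, COC(C)(C)OC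
Why: Acetalization of the α-hydroxy acid gives the five-membered dioxolanone in preference to larger rings, as known for malic acid; it protects C3 and the tertiary hydroxyl and leaves the C6 carboxyl free.

Step 2
Reactants: 2 dioxolanone acid
Product: 4 (3S)-3-hydroxy-3-methyloxolan-2-one, via dioxolanone alcohol 3 (not isolated)
Conditions: BH3·SMe2, THF, 0 °C to rt; MeOH; then cat. TsOH, CH2Cl2, rt
Reagents that add atoms: none
Why: Borane reduces the free carboxylic acid faster than the dioxolanone ester; the primary alcohol then transacylates onto C3 (5-exo) with loss of acetone, the known malic acid sequence, without touching C4.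

Step 3
Reactants: 4 hydroxy lactone; 5 allyl bromide
Product: 6 (3S)-3-methyl-3-(prop-2-enyloxy)oxolan-2-one
Conditions: NaH, cat. Bu4NI, DMF, 0 °C
Reagents that add atoms: none
Why: Williamson etherification of the tertiary alkoxide; the lactone has no α-hydrogen and no β-leaving group, so the elimination open to a citramalate diester cannot occur.

Step 4
Reactants: 6 allyloxy lactone
Product: 7 (3S)-5-hydroxy-3-methyl-3-(prop-2-enyloxy)pentan-2-one (in equilibrium with its cyclic hemiketal)
Conditions: MeLi (1.05 equiv), THF, −78 °C; AcOH quench
Reagents that add atoms: methyllithium, [Li]C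
Why: Mono-addition of an organolithium to a γ-lactone stops at the cyclic lithium hemiketalate at −78 °C; this installs C2 as the methyl ketone before any other carbonyl is present.

Step 5
Reactants: 7 hydroxy ketone
Product: 8 (3S)-3-methyl-4-oxo-3-(prop-2-enyloxy)pentanal
Conditions: Dess–Martin periodinane, NaHCO3, CH2Cl2, 0 °C to rt
Reagents that add atoms: none
Why: Oxidation of the primary alcohol drains the open form of the hemiketal equilibrium; buffered neutral conditions avoid β-elimination of the allyloxy group, and 8 is used crude.

Step 6
Reactants: 9 (4R)-4-benzyl-1,3-oxazolidin-2-one; 10 methyl 4-chloro-4-oxobutanoate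
Product: 11 methyl 4-[(4R)-4-benzyl-2-oxo-1,3-oxazolidin-3-yl]-4-oxobutanoate
Conditions: n-BuLi, THF, −78 °C; then 10
Reagents that add atoms: none
Why: N-Acylation of the lithiated oxazolidinone by the acid chloride is the standard preparation of Evans imides.

Step 7
Reactants: 11 succinate imide; 8 keto aldehyde
Product: 13 trans-lactone imide (C8 acyl oxazolidinone), via syn-aldol adduct 12 (not isolated)
Conditions: Bu2BOTf, i-Pr2NEt, CH2Cl2, −78 to 0 °C; 8, −78 to 0 °C; H2O2, pH 7 buffer, MeOH; then cat. TsOH, CH2Cl2, rt
Reagents that add atoms: none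
Why: Evans syn-aldol: the Z boron enolate adds to the aldehyde (not the ketone) through a Zimmerman–Traxler chair, and the (R)-auxiliary fixes C7 and C6 in the sense of 40 regardless of remote C4. The C6 hydroxyl then lactonizes onto the unhindered C12 ester to give the trans lactone.

Step 8
Reactants: 13 lactone imide
Product: 14 lactone acid (C8 CO2H)
Conditions: LiOH, H2O2, THF/H2O, 0 °C; Na2SO3; HCl to pH 2
Reagents that add atoms: lithium hydroperoxide (from LiOH and H2O2), [Li+].[O-]O
Why: Hydroperoxide cleaves the exocyclic imide carbonyl selectively; any opened lactone recloses on acidification to the only possible five-membered ring, and the trans arrangement is also the thermodynamic one.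

Step 9
Reactants: 14 lactone acid
Product: 16 C8 diazomethyl ketone, via acid chloride 15 (not isolated)
Conditions: (COCl)2, cat. DMF, CH2Cl2, 0 °C; then Me3SiCHN2, MeCN/THF, 0 °C to rt
Reagents that add atoms: trimethylsilyldiazomethane, C[Si](C)(C)C=[N+]=[N-]
Why: Acylation of a diazomethane equivalent by the acid chloride (first stage of an Arndt–Eistert sequence) brings in C9; the hindered C3 ketone does not react without a Lewis acid.

Step 10
Reactants: 16 diazoketone
Product: 18 C8 hydroxymethyl ketone, via trifluoroacetate ester 17 (not isolated)
Conditions: CF3CO2H, CH2Cl2, 0 °C; then NaHCO3, MeOH/H2O, rt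
Reagents that add atoms: trifluoroacetic acid, OC(=O)C(F)(F)F
Why: Protonation of the diazoketone, loss of N2 and capture by trifluoroacetate give the labile ester, which solvolyzes to the α-hydroxy ketone; allyl ether, lactone and methyl ketone are inert to these conditions.

Step 11
Reactants: 18 hydroxymethyl ketone
Product: 19 C8,C9 diol
Conditions: Me4NBH(OAc)3, MeCN/AcOH, −30 °C
Reagents that add atoms: none
Why: Hydroxyl-directed (Saksena–Evans) reduction: the C9 hydroxyl binds boron and delivers hydride intramolecularly, so the unhydroxylated C3 ketone is spared. Hydride adds anti to the larger C6 branch of C7 (Felkin–Anh), which gives the C8 configuration of 40.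

Step 12
Reactants: 19 diol
Product: 20 C8,C9 bis(tert-butyldimethylsilyl) ether
Conditions: TBSOTf, 2,6-lutidine, CH2Cl2, −78 to 0 °C
Reagents that add atoms: tert-butyldimethylsilyl trifluoromethanesulfonate, CC(C)(C)[Si](C)(C)OS(=O)(=O)C(F)(F)F
Why: Silyl triflate with lutidine silylates both hydroxyls quickly at low temperature, before the free C8 hydroxyl can translactonize.

Step 13
Reactants: 20 bis-silyl ether
Product: 22 C3 bromomethyl ketone, via trimethylsilyl enol ether 21 (not isolated)
Conditions: Me3SiOTf, Et3N, CH2Cl2, −20 °C; then NBS, NaHCO3, THF, −78 to 0 °C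
Reagents that add atoms: N-bromosuccinimide, O=C1CCC(=O)N1Br
Why: Soft enolization silylates the ketone (whose only α-hydrogens are on C2) much faster than the lactone; the silyl enol ether is brominated far faster than the allyl ether.

Step 14
Reactants: 22 bromoketone
Product: 23 C9 primary alcohol
Conditions: camphorsulfonic acid (0.2 equiv), MeOH/CH2Cl2, 0 °C
Reagents that add atoms: none
Why: Acidic methanolysis removes a primary silyl ether selectively in the presence of the secondary one; acid is used because amine-buffered fluoride would alkylate on the bromoketone.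

Step 15
Reactants: 23 alcohol
Product: 24 C9 aldehyde
Conditions: Dess–Martin periodinane, NaHCO3, CH2Cl2, 0 °C
Reagents that add atoms: none
Why: Neutral oxidation to the α-silyloxy aldehyde without epimerizing C8 or disturbing the bromoketone.

Step 16
Reactants: 24 bromoketone aldehyde
Product: 25 eight-membered β-hydroxy ketone (C9 epimers)
Conditions: SmI2 (2.2 equiv), THF, −78 °C, slow addition, 0.005 M
Reagents that add atoms: none
Why: SmI2-mediated Reformatsky-type aldol: two-electron reduction of the C–Br bond gives a trivalent samarium enolate at C2, which adds to the chelated C9 aldehyde and closes the eight-membered ring, a closure with precedent for bromoketone aldehydes. The new C9 centre is oxidized next, and without additive the α-alkoxy ketone is not cleaved.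

Step 17
Reactants: 25 β-hydroxy ketone
Product: 26 cyclooctane-3,9-dione
Conditions: Dess–Martin periodinane, NaHCO3, CH2Cl2, rt
Reagents that add atoms: none
Why: Periodinane oxidation of β-hydroxy ketones to 1,3-diketones is reliable; enolization lies between the carbonyls (C2), so C8 is not at risk.

Step 18
Reactants: 26 dione
Product: 27 C9 enol acetate (C3 enone; O-allyl)
Conditions: Ac2O, Et3N, cat. DMAP, CH2Cl2, 0 °C
Reagents that add atoms: acetic anhydride, CC(=O)OC(C)=O
Why: O-Acylation of the diketonate takes place at the oxygen remote from quaternary C4, as in enol ether formation from 4,4-disubstituted cyclohexane-1,3-diones. DMAP makes the acyl transfer reversible, so the less congested C9 enol acetate is also the thermodynamic isomer; the ring holds C2=C9 cis.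

Step 19
Reactants: 27 enol acetate
Product: 28 C9 enol acetate with C4 (E)-prop-1-enyl ether
Conditions: [Ir(cod)(PMePh2)2]PF6 (3 mol %, activated with H2), THF, rt
Reagents that add atoms: none
Why: The cationic iridium hydride isomerizes allyl ethers to (E)-propenyl ethers by a 1,3-hydrogen shift; the enone, enol ester and silyl ether do not react. The step is placed last so that the acid-labile enol ether meets no further reagent.

Step 20
Reactants: 28 propenyl ether enol acetate
Product: 30 oxolanone-bridged cyclodecane-3,9-dione (C10 epimers), via cyclobutane photoadduct 29 (not isolated)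
Conditions: hν (λ > 340 nm, Pyrex), degassed MeCN, 0.005 M, rt; then K2CO3, MeOH, 0 °C
Reagents that add atoms: none
Why: Proposed new method: an intramolecular de Mayo reaction on an eight-membered β-acetoxy enone; the closest known reaction type is the [2+2] photocycloaddition of tethered alkenes to enol esters of 1,3-diketones followed by retro-aldol cleavage, together with the [2+2] additions of cyclooctenones to electron-rich alkenes. The triplet enone bonds C2 to C1 of the enol ether held two atoms away (C4, O), closing the oxolane ring in 5-exo fashion, and the C9 and C10 radicals then combine to the cyclobutane. If the enone relaxes to its strained E isomer instead, polar attack of the nucleophilic C10 on electrophilic C9 followed by C2–C1 collapse gives the same constitution. Methoxide removes the tertiary acetate, and the C9 alkoxide cleaves C2–C9 in a retro-aldol step driven by cyclobutane strain, so the ten-membered ring arises by fragmentation of the bicycle rather than by cyclization. C1 becomes a bridgehead whose configuration is dictated by C4 through the one-atom oxygen bridge, while C10 forms as a mixture and is sp2 later. The step needs straight rather than crossed addition, secured by the five-membered first closure and the enol ether polarity, and it needs the enol oxygen on C9, secured in step 18. Dilution suppresses dimerization, and the long-wavelength filter limits α-cleavage at C3–C4.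

Step 21
Reactants: 30 dione
Product: 32 3(2H)-furanone C9 ketone (C10 epimers), via C3 trimethylsilyl enol ether 31 (not isolated)
Conditions: LiN(SiMe3)2 (1.05 equiv), Me3SiCl, THF, −78 °C; then Pd(OAc)2, MeCN, rt
Reagents that add atoms: none
Why: Saegusa–Ito dehydrogenation: kinetic deprotonation takes the unhindered C2 methylene of the five-membered ketone rather than the tertiary C8 or C10 hydrogens, and the palladium enolate loses the syn C1 hydrogen to give the vinylogous ester.

Step 22
Reactants: 32 furanone ketone
Product: 33 C11 dimethylaminomethyl lactone (Mannich base)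
Conditions: LiN(SiMe3)2 (1.05 equiv), THF, −78 to −40 °C; LiN(iPr)2 (1.1 equiv), −78 °C; CH2=NMe2+ I− (1.05 equiv), −78 to 0 °C
Reagents that add atoms: N,N-dimethylmethyleneiminium iodide, C=[N+](C)C.[I-]
Why: Sequential dianion formation: the first base removes C10–H, which is α to C9 and γ to the furanone carbonyl, and so masks the C9 ketone as a delocalized enolate; the second forms the lactone enolate. As in dianion alkylations, the more basic site alone captures the iminium salt (Mannich reaction); the C11 configuration is irrelevant.

Step 23
Reactants: 33 Mannich base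
Product: 35 C10=C14 dienone (still Mannich base), via C10 phenylselenide 34 (not isolated)
Conditions: LiN(SiMe3)2 (1.05 equiv), THF, −78 °C; PhSeCl; then H2O2, pyridine, CH2Cl2, 0 °C
Reagents that add atoms: none
Why: α-Selenenylation of the most acidic position, then selenoxide syn-elimination, which can only use the C14 hydrogens because C1 and C9 carry none. No Michael acceptor is present while the enolate exists.

Step 24
Reactants: 35 dienone Mannich base
Product: 37 α-methylene lactone dienone, via trimethylammonium iodide 36 (not isolated)
Conditions: MeI, CH2Cl2/MeOH, rt; then aq. NaHCO3, EtOAc, rt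
Reagents that add atoms: none
Why: Quaternization and mild-base elimination of the Mannich base is the standard last stage of lactone α-methylenation and needs no strong base beside the dienone.

Step 25
Reactants: 37 silyl ether
Product: 38 C8 alcohol
Conditions: HF·pyridine, THF, 0 °C to rt
Reagents that add atoms: none
Why: Buffered acidic fluoride removes the secondary silyl ether without the basic conditions that would epimerize the α-hydroxy ketone or add to the enones.

Step 26
Reactants: 38 alcohol
Product: 39 C8 methacrylate C9 ketone
Conditions: methacrylic anhydride, Et3N, cat. DMAP, CH2Cl2, 0 °C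
Reagents that add atoms: methacrylic anhydride, C=C(C)C(=O)OC(=O)C(C)=C
Why: DMAP-catalysed acylation of the only hydroxyl; C9 is still a ketone, so no hydroxyl differentiation is needed, and acylation at 0 °C outruns translactonization.

Step 27
Reactants: 39 enone
Product: 40 target (CNP0142847.1)
Conditions: NaBH4, CeCl3·7H2O, MeOH, −78 °C
Reagents that add atoms: none
Why: Luche 1,2-reduction of the only ketone-type carbonyl; the vinylogous ester, lactone and esters are inert at −78 °C. Hydride should enter from the face opposite the C8 ester and the oxygen bridge, which lie on the same side of the macrocycle, giving the 8,9-cis alcohol (9S).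

## Compound list

1 | (S)-citramalic acid | C[C@](O)(CC(=O)O)C(=O)O | starting material
2 | 2-[(4S)-2,2,4-trimethyl-5-oxo-1,3-dioxolan-4-yl]acetic acid | C[C@@]1(CC(=O)O)OC(C)(C)OC1=O | intermediate
3 | (5S)-5-(2-hydroxyethyl)-2,2,5-trimethyl-1,3-dioxolan-4-one (not isolated) | C[C@@]1(CCO)OC(C)(C)OC1=O | intermediate
4 | (3S)-3-hydroxy-3-methyloxolan-2-one | C[C@]1(O)CCOC1=O | intermediate
5 | allyl bromide | C=CCBr | starting material
6 | (3S)-3-methyl-3-(prop-2-enyloxy)oxolan-2-one | C[C@]1(OCC=C)CCOC1=O | intermediate
7 | (3S)-5-hydroxy-3-methyl-3-(prop-2-enyloxy)pentan-2-one | CC(=O)[C@@](C)(OCC=C)CCO | intermediate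
8 | (3S)-3-methyl-4-oxo-3-(prop-2-enyloxy)pentanal | CC(=O)[C@@](C)(OCC=C)CC=O | intermediate
9 | (4R)-4-benzyl-1,3-oxazolidin-2-one | O=C1OC[C@@H](Cc2ccccc2)N1 | starting material
10 | methyl 4-chloro-4-oxobutanoate | COC(=O)CCC(=O)Cl | starting material
11 | methyl 4-[(4R)-4-benzyl-2-oxo-1,3-oxazolidin-3-yl]-4-oxobutanoate | COC(=O)CCC(=O)N1C(=O)OC[C@H]1Cc1ccccc1 | intermediate
12 | syn-aldol adduct: C6 hydroxyl, C7 bearing CH2CO2Me and the C8 acyl oxazolidinone, chain C5H2–C4(CH3)(O-allyl)–C(=O)CH3; C4, C6, C7 as in 40 (not isolated) | O=C1OC[C@@H](Cc2ccccc2)N1C(=O)[C@H](CC(=O)OC)[C@@H](O)C[C@](C)(OCC=C)C(C)=O | intermediate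
13 | trans-γ-lactone (O on C6, carbonyl C12) with C7 bearing the C8 acyl (4R)-4-benzyloxazolidinone and C6 bearing CH2–C(CH3)(O-allyl)–C(=O)CH3 | O=C1OC[C@@H](Cc2ccccc2)N1C(=O)[C@@H]3CC(=O)O[C@H]3C[C@](C)(OCC=C)C(C)=O | intermediate
14 | trans-lactone C8 carboxylic acid (same side chain) | OC(=O)[C@@H]1CC(=O)O[C@H]1C[C@](C)(OCC=C)C(C)=O | intermediate
15 | trans-lactone C8 acid chloride (not isolated) | ClC(=O)[C@@H]1CC(=O)O[C@H]1C[C@](C)(OCC=C)C(C)=O | intermediate
16 | trans-lactone C8 diazomethyl ketone | [N-]=[N+]=CC(=O)[C@@H]1CC(=O)O[C@H]1C[C@](C)(OCC=C)C(C)=O | intermediate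
17 | trans-lactone C8 (trifluoroacetoxy)methyl ketone (not isolated) | FC(F)(F)C(=O)OCC(=O)[C@@H]1CC(=O)O[C@H]1C[C@](C)(OCC=C)C(C)=O | intermediate
18 | trans-lactone C8 hydroxymethyl ketone | OCC(=O)[C@@H]1CC(=O)O[C@H]1C[C@](C)(OCC=C)C(C)=O | intermediate
19 | trans-lactone C8,C9 diol (C8 as in 40) | OC[C@H](O)[C@@H]1CC(=O)O[C@H]1C[C@](C)(OCC=C)C(C)=O | intermediate
20 | C8,C9 bis(tert-butyldimethylsilyl) ether of 19 | CC(C)(C)[Si](C)(C)OC[C@H](O[Si](C)(C)C(C)(C)C)[C@@H]1CC(=O)O[C@H]1C[C@](C)(OCC=C)C(C)=O | intermediate
21 | C3 trimethylsilyl enol ether of 20 (not isolated) | CC(C)(C)[Si](C)(C)OC[C@H](O[Si](C)(C)C(C)(C)C)[C@@H]1CC(=O)O[C@H]1C[C@](C)(OCC=C)C(=C)O[Si](C)(C)C | intermediate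
22 | C3 bromomethyl ketone (C2 bromide) of 20 | CC(C)(C)[Si](C)(C)OC[C@H](O[Si](C)(C)C(C)(C)C)[C@@H]1CC(=O)O[C@H]1C[C@](C)(OCC=C)C(=O)CBr | intermediate
23 | bromoketone with free C9 hydroxyl and C8 silyl ether | OC[C@H](O[Si](C)(C)C(C)(C)C)[C@@H]1CC(=O)O[C@H]1C[C@](C)(OCC=C)C(=O)CBr | intermediate
24 | bromoketone C9 aldehyde | O=C[C@H](O[Si](C)(C)C(C)(C)C)[C@@H]1CC(=O)O[C@H]1C[C@](C)(OCC=C)C(=O)CBr | intermediate
25 | lactone-fused cyclooctanone: C3 ketone, C9 hydroxyl (epimers), C8 silyl ether, C4 O-allyl | CC(C)(C)[Si](C)(C)O[C@@H]1[C@@H]2CC(=O)O[C@H]2C[C@](C)(OCC=C)C(=O)CC1O | intermediate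
26 | lactone-fused cyclooctane-3,9-dione | CC(C)(C)[Si](C)(C)O[C@@H]1[C@@H]2CC(=O)O[C@H]2C[C@](C)(OCC=C)C(=O)CC1=O | intermediate
27 | C9 enol acetate of 26 (C3 ketone, cis C2=C9), O-allyl | CC(C)(C)[Si](C)(C)O[C@@H]1[C@@H]2CC(=O)O[C@H]2C[C@](C)(OCC=C)C(=O)/C=C\1OC(C)=O | intermediate
28 | C9 enol acetate with C4 (E)-prop-1-enyl ether (key-step precursor) | CC(C)(C)[Si](C)(C)O[C@@H]1[C@@H]2CC(=O)O[C@H]2C[C@](C)(O/C=C/C)C(=O)/C=C\1OC(C)=O | intermediate
29 | cyclobutane photoadduct: bonds C1–C2 and C9–C10, C9 tertiary acetate; C9 and C10 configurations not assigned (not isolated) | CC(C)(C)[Si](C)(C)O[C@@H]1[C@@H]2CC(=O)O[C@H]2C[C@]3(C)O[C@@H]4C(C)C1(OC(C)=O)[C@@H]4C3=O | intermediate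
30 | oxolanone-bridged cyclodecane-3,9-dione (C10 epimers), C8 silyl ether | CC(C)(C)[Si](C)(C)O[C@@H]1[C@@H]2CC(=O)O[C@H]2C[C@]2(C)O[C@@H](CC2=O)C(C)C1=O | intermediate
31 | C3 trimethylsilyl enol ether (C2=C3) of 30 (not isolated) | CC(C)(C)[Si](C)(C)O[C@@H]1[C@@H]2CC(=O)O[C@H]2C[C@]2(C)O[C@@H](C=C2O[Si](C)(C)C)C(C)C1=O | intermediate
32 | 3(2H)-furanone (C1=C2) with C9 ketone and C10 methyl (epimers) | CC(C)(C)[Si](C)(C)O[C@@H]1[C@@H]2CC(=O)O[C@H]2C[C@]2(C)OC(=CC2=O)C(C)C1=O | intermediate
33 | 32 carrying CH2NMe2 on C11 (C10, C11 epimers) | CC(C)(C)[Si](C)(C)O[C@@H]1[C@@H]2C(CN(C)C)C(=O)O[C@H]2C[C@]2(C)OC(=CC2=O)C(C)C1=O | intermediate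
34 | C10 phenylselenide of 33 (not isolated) | CC(C)(C)[Si](C)(C)O[C@@H]1[C@@H]2C(CN(C)C)C(=O)O[C@H]2C[C@]2(C)OC(=CC2=O)C(C)([Se]c3ccccc3)C1=O | intermediate
35 | C10=C14 methylene dienone with C11 CH2NMe2 | CC(C)(C)[Si](C)(C)O[C@@H]1[C@@H]2C(CN(C)C)C(=O)O[C@H]2C[C@]2(C)OC(=CC2=O)C(=C)C1=O | intermediate
36 | trimethylammonium iodide of 35 (not isolated) | CC(C)(C)[Si](C)(C)O[C@@H]1[C@@H]2C(C[N+](C)(C)C)C(=O)O[C@H]2C[C@]2(C)OC(=CC2=O)C(=C)C1=O.[I-] | intermediate
37 | α-methylene lactone, C10=C14, C9 ketone, C8 silyl ether | CC(C)(C)[Si](C)(C)O[C@@H]1[C@@H]2C(=C)C(=O)O[C@H]2C[C@]2(C)OC(=CC2=O)C(=C)C1=O | intermediate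
38 | C8 alcohol of 37 | O[C@@H]1[C@@H]2C(=C)C(=O)O[C@H]2C[C@]2(C)OC(=CC2=O)C(=C)C1=O | intermediate
39 | C8 methacrylate, C9 ketone | C=C(C)C(=O)O[C@@H]1[C@@H]2C(=C)C(=O)O[C@H]2C[C@]2(C)OC(=CC2=O)C(=C)C1=O | intermediate
40 | CNP0142847.1 (4S,6S,7R,8R,9S) | C=C(C)C(=O)O[C@@H]1[C@@H]2C(=C)C(=O)O[C@H]2C[C@]2(C)OC(=CC2=O)C(=C)[C@@H]1O | target

## Step count and risks

Total steps: 27. Longest linear sequence: 26 (steps 1–5 and 7–27; step 6 is the side branch).

**Step 20 (key step; proposed new method).**
- What may go wrong: the excited cyclooctenone may relax by cis–trans isomerization and decompose or dimerize; addition may be crossed; α-cleavage at C3–C4 may compete; or the tertiary acetate may resist methanolysis so that the retro-aldol does not start.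
- Fallback (known chemistry, furanone first, then acylative ring closure), from 20 back to 32. One-pot isomerization ([Ir(cod)(PMePh2)2]PF6) and mild acid hydrolysis of the allyl ether give the tertiary hydroxy ketone F1. Double deprotonation with LiN(iPr)2 and acylation with N-propionylimidazole give the β-diketone F2. Cat. TsOH cyclizes and dehydrates F2 to the 5-ethyl-3(2H)-furanone F3, the classical route to this heterocycle. Camphorsulfonic acid in MeOH frees the primary alcohol F4. Oxidation (TEMPO/PhI(OAc)2, then NaClO2) gives the acid F5, and Me3SiCHN2 gives the methyl ester F6. LiN(SiMe3)2 at high dilution then deprotonates the ethyl group, the γ-position of the vinylogous ester, and the anion acylates on the C9 ester (intramolecular Claisen condensation), giving 32 as its stabilized enolate.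

**Step 16 (eight-membered ring closure).**
- What may go wrong: simple debromination, intermolecular aldol coupling, or reductive loss of the α-allyloxy group if the ring closes slowly.
- Fallback (closure at the ester oxidation level), from 20 back to 26. Camphorsulfonic acid in MeOH gives the primary alcohol F7. Oxidation gives the acid F8 and Me3SiCHN2 the methyl ester F9. LiN(SiMe3)2 (or TiCl4/Bu3N) at high dilution forms the C2 enolate of the methyl ketone, which acylates on the C9 ester (Claisen-type cyclization). This gives dione 26 directly as its diketonate, without bromination, SmI2 or the second oxidation.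

**Step 18 (site of enol acetylation).**
- What may go wrong: acylation on the C3 oxygen, because the C8 silyl ether also crowds C9; that isomer would lead to crossed cycloaddition.
- Fallback (vinylogous amide in place of the enol ester), from 26 back to 30. Condensation with pyrrolidine, which attacks only the carbonyl carbon not flanked by the quaternary centre, gives the C9 enaminone F10. Iridium-catalysed isomerization gives the propenyl ether F11. Irradiation, then aqueous acid, gives 30 by [2+2] photocycloaddition, retro-Mannich fragmentation and hydrolysis.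

**Step 22 (lactone Mannich reaction beside a ketone).**
- What may go wrong: incomplete first deprotonation leaves the C9 ketone free, so the second base enolizes toward C8, or the iminium salt is captured at C10 or C2.
- Fallback (separate masking of the ketone), from 32 back to 33. Et3SiOTf/Et3N gives the C9 silyl dienol ether F12. LiN(iPr)2 then forms only the lactone enolate, and Eschenmoser's salt gives the Mannich base F13. Dilute acid on work-up returns the ketone, giving 33.

**Step 27 (configuration at C9).**
- What may go wrong: poor facial selectivity if the macrocycle presents the other carbonyl face, or slow conjugate reduction of the methylene lactone if the temperature rises.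
- Fallback (correction by inversion), from 39 back to 40. If the 9-epimeric alcohol F14 predominates, Mitsunobu reaction with chloroacetic acid (PPh3, DIAD) gives the inverted chloroacetate F15. Thiourea with NaHCO3 removes the chloroacetyl group without touching the methacrylate, giving 40.

## Further compounds

F1 | step 20 | C4 tertiary alcohol of 20 (allyl removed) | CC(C)(C)[Si](C)(C)OC[C@H](O[Si](C)(C)C(C)(C)C)[C@@H]1CC(=O)O[C@H]1C[C@](C)(O)C(C)=O
F2 | step 20 | β-diketone from C2-propionylation of F1 | CC(C)(C)[Si](C)(C)OC[C@H](O[Si](C)(C)C(C)(C)C)[C@@H]1CC(=O)O[C@H]1C[C@](C)(O)C(=O)CC(=O)CC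
F3 | step 20 | 5-ethyl-3(2H)-furanone (C1 ethyl = C10, C14), bis-silyl ether | CC(C)(C)[Si](C)(C)OC[C@H](O[Si](C)(C)C(C)(C)C)[C@@H]1CC(=O)O[C@H]1C[C@]1(C)OC(CC)=CC1=O
F4 | step 20 | C9 primary alcohol of F3 | OC[C@H](O[Si](C)(C)C(C)(C)C)[C@@H]1CC(=O)O[C@H]1C[C@]1(C)OC(CC)=CC1=O
F5 | step 20 | C9 carboxylic acid of F3 | OC(=O)[C@H](O[Si](C)(C)C(C)(C)C)[C@@H]1CC(=O)O[C@H]1C[C@]1(C)OC(CC)=CC1=O
F6 | step 20 | C9 methyl ester of F3 | COC(=O)[C@H](O[Si](C)(C)C(C)(C)C)[C@@H]1CC(=O)O[C@H]1C[C@]1(C)OC(CC)=CC1=O
F7 | step 16 | C9 primary alcohol of methyl ketone 20 | OC[C@H](O[Si](C)(C)C(C)(C)C)[C@@H]1CC(=O)O[C@H]1C[C@](C)(OCC=C)C(C)=O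
F8 | step 16 | C9 carboxylic acid of methyl ketone 20 | OC(=O)[C@H](O[Si](C)(C)C(C)(C)C)[C@@H]1CC(=O)O[C@H]1C[C@](C)(OCC=C)C(C)=O
F9 | step 16 | C9 methyl ester of methyl ketone 20 | COC(=O)[C@H](O[Si](C)(C)C(C)(C)C)[C@@H]1CC(=O)O[C@H]1C[C@](C)(OCC=C)C(C)=O
F10 | step 18 | C9 pyrrolidine enaminone of 26 (O-allyl) | CC(C)(C)[Si](C)(C)O[C@@H]1[C@@H]2CC(=O)O[C@H]2C[C@](C)(OCC=C)C(=O)/C=C\1N3CCCC3
F11 | step 18 | C9 pyrrolidine enaminone with (E)-propenyl ether | CC(C)(C)[Si](C)(C)O[C@@H]1[C@@H]2CC(=O)O[C@H]2C[C@](C)(O/C=C/C)C(=O)/C=C\1N3CCCC3
F12 | step 22 | C9 triethylsilyl dienol ether (C9=C10) of 32 | CC(C)(C)[Si](C)(C)O[C@@H]1[C@@H]2CC(=O)O[C@H]2C[C@]2(C)OC(=CC2=O)C(C)=C1O[Si](CC)(CC)CC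
F13 | step 22 | F12 carrying CH2NMe2 on C11 | CC(C)(C)[Si](C)(C)O[C@@H]1[C@@H]2C(CN(C)C)C(=O)O[C@H]2C[C@]2(C)OC(=CC2=O)C(C)=C1O[Si](CC)(CC)CC
F14 | step 27 | 9-epimer of 40 | C=C(C)C(=O)O[C@@H]1[C@@H]2C(=C)C(=O)O[C@H]2C[C@]2(C)OC(=CC2=O)C(=C)[C@H]1O
F15 | step 27 | C9 chloroacetate of 40 | C=C(C)C(=O)O[C@@H]1[C@@H]2C(=C)C(=O)O[C@H]2C[C@]2(C)OC(=CC2=O)C(=C)[C@@H]1OC(=O)CCl
A1 | alternative 1 | dimethyl 2-acylsuccinate with the C4 dioxolanone (C7 epimers) | COC(=O)CC(C(=O)OC)C(=O)C[C@]1(C)OC(C)(C)OC1=O
A2 | alternative 1 | trans-paraconate carrying the C4 dioxolanone | COC(=O)[C@@H]1CC(=O)O[C@H]1C[C@]2(C)OC(C)(C)OC2=O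
A3 | alternative 2 | oxygen-bridged hydroazulene with C6 tertiary alcohol and C14 mesylate (C6, C10 configurations not specified) | COc1ccc(CO[C@@H]2[C@H](CC(=O)OC)C4(O)C[C@]3(C)O[C@@H](C=C3O[Si](C(C)C)(C(C)C)C(C)C)C4(COS(C)(=O)=O)[C@@H]2O[Si](C)(C)C(C)(C)C)cc1
A4 | alternative 2 | oxygen-bridged cyclodecane C6 ketone with C10 methylene | COc1ccc(CO[C@@H]2[C@H](CC(=O)OC)C(=O)C[C@]3(C)O[C@@H](C=C3O[Si](C(C)C)(C(C)C)C(C)C)C(=C)[C@@H]2O[Si](C)(C)C(C)(C)C)cc1
A5 | alternative 3 | C2 iodoalkyne C3 aldehyde, open chain | C=C(C)C(=O)O[C@H]([C@@H]1C(=C)C(=O)O[C@H]1C[C@](C)(O[Si](CC)(CC)CC)C=O)[C@@H](O[Si](C)(C)C(C)(C)C)C(=C)C#CI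
A6 | alternative 3 | ten-membered cycloalkynol (C3 epimers) | C=C(C)C(=O)O[C@@H]1[C@@H]2C(=C)C(=O)O[C@H]2C[C@](C)(O[Si](CC)(CC)CC)C(O)C#CC(=C)[C@@H]1O[Si](C)(C)C(C)(C)C
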